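At 50 min the theta flask is due to be read, and this note is for you as you take over the bench. Its Xa and Xb turn into Xp, and its Xb charge is 5.50 times its Xa charge. The earlier flasks and the questions are these:

| flask | Xa | Xb | Xp | time |
|---|---|---|---|---|
| delta | 0.150 M | 0.165 M |  |  |
| zeta | 0.0900 M | 0.105 M |  |  |
| beta | 0.150 M | 0.0830 M |  |  |
| epsilon | 0.150 M | 0.165 M | 0.0450 M |  |
| theta | 0.0300 M | 0.165 M |  | 50 min |

- delta run (time / min: [Xp] / M): 3.8: 0.0150; 12: 0.0320; 22: 0.0423; 35: 0.0508; 50: 0.0519
- zeta run (time / min: [Xp] / M): 3.8: 0.0080; 12: 0.0162; 22: 0.0222; 35: 0.0263; 50: 0.0304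
- beta run (time / min: [Xp] / M): 3.8: 0.0090; 12: 0.0228; 22: 0.0308; 35: 0.0365; 50: 0.0371
- epsilon run (time / min: [Xp] / M): 3.8: 0.0567; 12: 0.0711; 22: 0.0801; 35: 0.0820; 50: 0.0861

(each reading ± 0.001 M)

* apparent order in [Xb] of the starting rate, round the charge of the delta run (the rate where two percent of its Xa have turned into Xp)
* apparent order in [Xa] of the starting rate, round the charge of the delta run (the rate where two percent of its Xa have turned into Xp) (one fixed amount of Xp, the same in the runs compared)
* Xp in the theta run at 50 min, as a share of the Xa charged

- Overall: Xa + Xb -> Xp.
- Constant volume, constant temperature.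
- Bound and free are read together.
- "The second partner" is Xb.
- An order is taken over about fifteen percent of the charge, up and down.

Please do not add Xb to theta in the hope of a proportional gain in speed. Beta has half of delta's Xb and the same Xa, yet over the first two readings taken together it makes 0.677 of delta's Xp. Dividing the log of that ratio by the log of the Xb ratio gives 0.569. I carry this number as the Xb order, the power of the Xb charge that the early rate follows, averaged between beta's charge and delta's. It is a reading and has the scatter of those early points in it.

The forecast gives 0.45 for the Xb order, adding “perhaps less locally if saturating”. It gives 0.85 for the Xa order and 43% of theta's Xa charge as Xp at 50 min. My Xb order of 0.569 stands higher than the forecast's, and I make no reckoning of my own for the other two.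

The flask gives an Xb order of 0.61, an Xa order of 1.0, and 35.1% of theta's Xa charge as Xp.

    Xa + Xb → Xp (0.5826 /M/min)
    Xa + Xb → Xq (0.5178 /M/min)
    2 Xb ⇌ Xb2, settled at all times (27.00 /M)
    Xp + Xb → Xq (0.2184 /M/min)

The Xb order stands below one because Xb pairs up as Xb2: without that pairing, delta's order is 1.0 instead of 0.61. Zeta is the second flask for the carried number: it has 0.600 of delta's Xa and 0.636 of delta's Xb. Starting from delta's rate of 0.0038 M/min, the Xa order of 1.0 and my Xb order of 0.569 put zeta's rate at 0.00173 M/min. With the same small amount of Xp made, zeta's simulated rate is 0.0017 M/min.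

The runs are calculated from invented constants, and the scatter is random.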